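Overview: trisindolal 9 is cut at one methine–C3(indole) bond. In the forward direction, the CH2 of diindolylmethane aldehyde 6 and C3–H of indole 7, two electron-rich C–H partners of like polarity, are joined by a two-electron oxidation (DDQ cross-dehydrogenative coupling, cation-pool order).
Enabling feature: the bridging carbon sits on C3 of the formyl-free indole ring. That ring's N1 lone pair, relayed through C2=C3, expels hydride and carries the charge as a 3-alkylideneindoleninium ion, while the C2–CHO group keeps the other indole ring out of the oxidation.
6 comes from alcohol 5 (MnO2). 5 comes from C3-alkylation of (indol-2-yl)methanol 3 by the azafulvene released from gramine methiodide 2, itself made from gramine 1.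
No ring is formed in the route: all three indole rings are bought intact, and no protecting group is used.

Key step: step 4

Assumption: the methine carbon carries two identical indol-3-yl groups, so the structure has no stereocentre and is achiral; no enantiocontrol is needed or possible.

Step 1
Reactants: 1 gramine [1-(1H-indol-3-yl)-N,N-dimethylmethanamine]
Product: 2 (1H-indol-3-ylmethyl)trimethylammonium iodide (gramine methiodide)
Conditions: MeI (excess), EtOH, 0 °C to rt; salt collected by filtration
Reagents that add atoms: methyl iodide, CI
Why: Menshutkin quaternisation of the aliphatic tertiary amine, which is far more nucleophilic than the indole N or C3, turns NMe2 into the neutral leaving group NMe3, while excess MeI and precipitation of the salt suppress transfer of the indolylmethyl group between amines; no stereocentre is formed.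

Step 2
Reactants: 2 (1H-indol-3-ylmethyl)trimethylammonium iodide; 3 (1H-indol-2-yl)methanol
Product: 5 [3-(1H-indol-3-ylmethyl)-1H-indol-2-yl]methanol, via 3-methylene-3H-indole 4 (not isolated)
Conditions: 3 (slight excess), H2O, 100 °C, sealed tube
Reagents that add atoms: none
Why: In this gramine-type elimination–addition (a Friedel–Crafts-type C3 alkylation), loss of NMe3 from 2 releases azafulvene 4, which is captured at its exocyclic carbon by C3 of 3, the only free enamine carbon of this more nucleophilic 2-alkylindole, and O-alkylation is reversible under the conditions whereas C-alkylation is not; no stereocentre is formed.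

Step 3
Reactants: 5 [3-(1H-indol-3-ylmethyl)-1H-indol-2-yl]methanol
Product: 6 3-(1H-indol-3-ylmethyl)-1H-indole-2-carbaldehyde
Conditions: activated MnO2 (10 equiv), CH2Cl2/acetone, rt
Reagents that add atoms: none
Why: Heterogeneous MnO2 oxidation of an indol-2-ylmethanol (a benzylic-type alcohol) is the standard access to indole-2-carbaldehydes and stops at the conjugated aldehyde, while the free N–H groups and the CH2 bridge should survive short contact at rt; no stereocentre is formed.

Step 4
Reactants: 6 3-(1H-indol-3-ylmethyl)-1H-indole-2-carbaldehyde; 7 indole
Product: 9 trisindolal [3-(di(1H-indol-3-yl)methyl)-1H-indole-2-carbaldehyde], via diindolylmethylium hydroquinonate 8 (not isolated)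
Conditions: DDQ (1.0 equiv), 4 Å MS, MeCN/CH2Cl2, −20 °C, 20 min; then 7 (1.5 equiv), −20 °C to rt; aq NaHCO3 wash
Reagents that add atoms: none
Why: DDQ forms a charge-transfer complex with the formyl-free, more electron-rich indole ring of 6 and removes hydride from the doubly indol-3-ylic CH2, the N1 lone pair of that ring pushing through C2=C3 to give the persistent, cyanine-like 3-alkylideneindoleninium (vinylogous iminium) ion 8 with DDQH− as counter-ion; indole 7, added only when the quinone is spent, attacks the exocyclic methine carbon through C3, and DDQH− takes up the proton of the rearomatisation. The closest known reaction type is the DDQ-mediated cross-dehydrogenative coupling of the 3-indolylmethyl C–H bond of N–H 3-(arylmethyl)indoles with carbon nucleophiles, which runs through the same kind of ion, as does the DDQ side-chain oxidation of 3-alkylindoles in wet THF; addition of an indole to such an ion is the product-forming step of the acid-catalysed tris(indolyl)methane syntheses. No ring is closed, and no stereocentre is created because the new methine carries two identical indol-3-yl groups. Site selectivity of the oxidation is secured by the substrate: only the bridging C–H bonds overlap with an unperturbed indole enamine, whereas the 2-formyl group lowers the HOMO of its own ring, is itself inert to DDQ and keeps 8 electrophilic enough for a neutral π-nucleophile. Chemoselectivity against oxidation of 7 and against over-oxidation of 9 to the triindolylmethylium dye is secured by the cation-pool order of addition with exactly one equivalent of DDQ, so that neither 7 nor 9 should meet the oxidant. The medium holds no acid stronger than the sparingly soluble DDQH2, which should spare the free, hindered CHO group from bis(indolyl)methane formation and the product from retro-Friedel–Crafts scrambling.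

Compound list
1 | gramine [1-(1H-indol-3-yl)-N,N-dimethylmethanamine] | CN(C)Cc1c[nH]c2ccccc12 | starting material
2 | (1H-indol-3-ylmethyl)trimethylammonium iodide | C[N+](C)(C)Cc1c[nH]c2ccccc12.[I-] | intermediate
3 | (1H-indol-2-yl)methanol | OCc1cc2ccccc2[nH]1 | starting material
4 | 3-methylene-3H-indole (azafulvene, not isolated) | C=C1C=Nc2ccccc12 | intermediate
5 | [3-(1H-indol-3-ylmethyl)-1H-indol-2-yl]methanol | OCc1[nH]c2ccccc2c1Cc1c[nH]c2ccccc12 | intermediate
6 | 3-(1H-indol-3-ylmethyl)-1H-indole-2-carbaldehyde | O=Cc1[nH]c2ccccc2c1Cc1c[nH]c2ccccc12 | intermediate
7 | indole | c1ccc2[nH]ccc2c1 | starting material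
8 | (2-formyl-1H-indol-3-yl)(1H-indol-3-yl)methylium 2,3-dichloro-5,6-dicyano-4-hydroxyphenolate, drawn as the 3-alkylideneindoleninium form (delocalised ion, C=C geometry not defined, not isolated) | O=Cc1[nH]c2ccccc2c1C=C1C=[NH+]c2ccccc12.N#Cc1c(O)c(Cl)c(Cl)c([O-])c1C#N | intermediate
9 | trisindolal [3-(di(1H-indol-3-yl)methyl)-1H-indole-2-carbaldehyde], achiral | O=Cc1[nH]c2ccccc2c1C(c1c[nH]c2ccccc12)c1c[nH]c2ccccc12 | target

Total step count: 4
Longest linear sequence: 4 steps (1 → 2 → 5 → 6 → 9)

Steps most likely to fail

Step 4 (key step). Several processes may interfere:
- covalent capture of the cation by the hydroquinonate;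
- hydride exchange between freshly formed product and remaining cation, which amounts to over-oxidation to the triaryl dye cation and back-reduction of the substrate;
- attack of indole on residual quinone.

The fallback sets out from 7 and comes back at 9. It makes the same bond at the aldehyde oxidation level by a classical acid-catalysed double Friedel–Crafts condensation. Commercial ethyl 3-formyl-1H-indole-2-carboxylate F1 is condensed with two equivalents of 7 (cat. p-TsOH, MeCN, rt) to give ethyl 3-[di(1H-indol-3-yl)methyl]-1H-indole-2-carboxylate F2. The ester shields the future formyl carbon from indole during the acid step. LiAlH4 in THF then gives {3-[di(1H-indol-3-yl)methyl]-1H-indol-2-yl}methanol F3, and MnO2 in CH2Cl2/acetone gives 9.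

Step 2. The azafulvene may be lost through hydrolysis and self-condensation with extrusion of formaldehyde. Capture at oxygen may persist, or the acid-sensitive 2-hydroxymethylindole may oligomerise on heating.

The fallback sets out from 7 and comes back at 5. It swaps the roles of the partners: parent indole becomes the nucleophile, and the electrophile carries an ester whose parent indole is too poor a nucleophile to self-condense. Commercial ethyl 1H-indole-2-carboxylate F4 undergoes a Mannich reaction (aq CH2O, Me2NH, AcOH) to give ethyl 3-[(dimethylamino)methyl]-1H-indole-2-carboxylate F5. Heating F5 with 7 in refluxing toluene (elimination–addition with loss of the amine) gives ethyl 3-(1H-indol-3-ylmethyl)-1H-indole-2-carboxylate F6. LiAlH4 in THF reduces F6 to 5.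

Step 3. Oxidation may compete at the doubly indolylic methylene bridge, or the polar N–H substrate may adsorb irreversibly on the oxide.

The fallback sets out from 2 (together with 7) and comes back at 6. It brings in the formyl carbon at the right oxidation level by directed metalation instead of alcohol oxidation. 2 and 7 in hot water (through 4) give 3,3'-diindolylmethane F7. In one pot, n-BuLi (2 equiv) then CO2 in THF gives dilithium 3,3'-methylenebis(indole-1-carboxylate) F8. One equivalent of t-BuLi at −78 °C gives the carbamate-directed 2-lithio derivative of the dilithium bis(carboxylate) F9. Quenching with DMF, followed by aqueous acid work-up in which both carbamates decarboxylate, gives 6. Unreacted F7 is recycled, because the monofunctionalisation is statistical.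

Further compounds
F1 | step 4 | ethyl 3-formyl-1H-indole-2-carboxylate | CCOC(=O)c1[nH]c2ccccc2c1C=O
F2 | step 4 | ethyl 3-[di(1H-indol-3-yl)methyl]-1H-indole-2-carboxylate | CCOC(=O)c1[nH]c2ccccc2c1C(c1c[nH]c2ccccc12)c1c[nH]c2ccccc12
F3 | step 4 | {3-[di(1H-indol-3-yl)methyl]-1H-indol-2-yl}methanol | OCc1[nH]c2ccccc2c1C(c1c[nH]c2ccccc12)c1c[nH]c2ccccc12
F4 | step 2 | ethyl 1H-indole-2-carboxylate | CCOC(=O)c1cc2ccccc2[nH]1
F5 | step 2 | ethyl 3-[(dimethylamino)methyl]-1H-indole-2-carboxylate | CCOC(=O)c1[nH]c2ccccc2c1CN(C)C
F6 | step 2 | ethyl 3-(1H-indol-3-ylmethyl)-1H-indole-2-carboxylate | CCOC(=O)c1[nH]c2ccccc2c1Cc1c[nH]c2ccccc12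
F7 | step 3 | 3,3'-diindolylmethane | c1ccc2c(c1)[nH]cc2Cc1c[nH]c2ccccc12
F8 | step 3 | dilithium 3,3'-methylenebis(indole-1-carboxylate) | [Li+].[Li+].[O-]C(=O)n1cc(Cc2cn(C([O-])=O)c3ccccc23)c2ccccc12
F9 | step 3 | 2-lithio derivative of the dilithium bis(carboxylate) | [Li+].[Li+].[Li]c1c(Cc2cn(C([O-])=O)c3ccccc23)c2ccccc2n1C([O-])=O
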